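I start with time: the cedar run reads 11.0 % electrophile at 5.00 min and 10.1 % at 15.0 min.

| setting | cedar | birch | flask |
|---|---|---|---|
| electrophile | 1 mM | 1 mM | 1.0 mM |
| nucleophile | 1 mM | 1 mM | 1.00 mM |
| free base | 0.70 mM | 1.1 mM | 0.500 mM |
| remark | run made earlier | run made earlier |  |
| time |  |  | 12 min |

| run | time / min | electrophile / % | target / % |
|---|---|---|---|
| cedar | 2.00 | 13.1 | 55.5 |
| cedar | 5.00 | 11.0 | 33.2 |
| cedar | 10.0 | 9.7 | 20.8 |
| cedar | 15.0 | 10.1 | 16.9 |
| birch | 4.00 | 0.7 | 43.2 |
| birch | 8.00 | 0.9 | 26.0 |
| birch | 10.0 | 0.4 | 21.6 |
| birch | 15.0 | 1.1 | 18.2 |

(readings scatter by 0.5 percentage points)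

- part of the electrophile that has reacted at 12 min
- share of the unused nucleophile that is free and not bound as protonated nucleophile, at 12 min

You suspect this flask stops when its 0.500 mM of free base has taken up acid, but I would follow one nucleophile molecule. At its fork it either attacks electrophile, setting one acid free, or catches acid and is bound. After the base charged has taken up its share of acid, and supposing every further acid is bound, each electrophile reacted costs two nucleophiles, one consumed and one bound. On that supposition the stall point, my acid ceiling, is nucleophile plus base charged, over twice the electrophile charged: 75.0 % for this flask.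

For cedar the ceiling is 85.0 %, yet its last reading puts 89.9 % reacted at 15.0 min, so by that scattered reading cedar has covered 32.7 % of the distance from ceiling to completion. Assuming the same share for this flask at 12 min, since the cedar readings change so little, I commit to 83.2 % reacted. The runs do not show how much nucleophile is bound, so the free share stays a guess.

The forecast says 83 % (79 % to 87 %) reacted and 0.3 % (0.05 % to 1.5 %) of the unused nucleophile free, holding that “binding is a strong but finite equilibrium”.

The flask gives 84.0 % reacted and 0.393 % of the unused nucleophile free, and it then holds 0.181 mM of acid set free. It stands 9 percentage points above the ceiling of 75.0 %, and twice that overrun, 0.181 mM, is the free acid.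

    electrophile + nucleophile → acid set free + target (k = 480 L mol⁻¹ s⁻¹)
    nucleophile + acid set free ⇌ protonated nucleophile, settled at all times (K = 1.40 × 10⁶ L mol⁻¹)
    acid set free + free base ⇌ salt of the base, settled at all times (K = 1.70 × 10⁸ L mol⁻¹)
    target ⇌ isomer of the product (K = 4.70, k = 0.00410 s⁻¹)

With 0.60 mM of nucleophile, the neighbour's ceiling falls to 55.0 %, while nucleophile, now the limiting reagent, allows 60.0 %, so I expect a value between the two. That neighbour flask gives 59.2 %.

The numbers in the tables are calculated on assumed constants; scatter was added.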